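The chain (C6 at the tetronic acid ring to C18 at the furan ring) is cut at C13=C14 (Julia–Kocienski) and at C5=C6 (tetronate aldol, dehydration), which leaves C6–C13 as a geranyl unit. The key step exploits that the C7 methyl stereocentre sits next to C6, an aldehyde carbon before it becomes the exocyclic alkene carbon of the butenolide ring: an ene-reductase saturates only the conjugated C7=C8 alkene and sets C7 (R) in one operation, sparing the C11=C12 alkene and the C13 acetate. Its precursor is the E,E-dienal 8-oxogeranyl acetate, made from geranyl acetate by allylic oxidation; the labile aldehyde product is trapped at once by the lithiated tetronate.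

Key step: step 2

Remarks on the chemistry
- The target is read as 5Z (ring oxygen and C7 cis), 7R, 11E, 13E, 15S. The structures of the key-step precursor (2E,6E) and product (7R) agree with this, and the sulfone needed is 2S; no structure had to be corrected.
- SeO2/t-BuOOH alone stops largely at the allylic alcohol, so step 1 carries an MnO2 stage.
- Assumption: a screen of ene-reductases provides an enzyme that gives the 7R aldehyde 4 in high enantiomeric purity.
- Design of the enzyme step: the C13 acetate is kept, since it steers SeO2 to the far E-methyl and does not activate the C11=C12 alkene. The enzymes are used purified, free of esterase and alcohol dehydrogenase activity. Aldehyde 4 is not protected but consumed at once in step 3.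
- Compounds 1, 5, 12, 13 and 19 are taken as commercial.

Step 1
Reactants: 1 geranyl acetate
Product: 3 (2E,6E)-3,7-dimethyl-8-oxoocta-2,6-dien-1-yl acetate, via allylic alcohol 2 (not isolated)
Conditions: SeO2 (0.3 equiv), salicylic acid (0.1 equiv), t-BuOOH (70% aq., 3 equiv), CH2Cl2, 0 °C to rt; aqueous work-up; crude, MnO2 (excess), CH2Cl2, rt; chromatography (removes selenium residues and any 6Z isomer)
Reagents that add atoms: tert-butyl hydroperoxide, CC(C)(C)OO (terminal oxygen source); selenium dioxide, O=[Se]=O (oxygen carrier, catalytic)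
Why: Sharpless-type SeO2 allylic oxidation (ene reaction followed by a [2,3]-sigmatropic shift) should hydroxylate the E-methyl of the distal, more electron-rich trisubstituted alkene, the acetate deactivating the C11=C12 alkene, and MnO2 then converges the alcohol/aldehyde mixture on the E enal without changing either alkene geometry.

Step 2
Reactants: 3 (2E,6E)-3,7-dimethyl-8-oxoocta-2,6-dien-1-yl acetate
Product: 4 (2E,7R)-3,7-dimethyl-8-oxooct-2-en-1-yl acetate
Conditions: R-selective ene-reductase of the Old Yellow Enzyme family (purified; chosen by screening a panel that includes YqjM, OPR1, NCR, OYE1–3 and OYE1 Trp116 variants), NADP+ (cat.), D-glucose, glucose dehydrogenase, potassium phosphate buffer pH 7.0, MTBE (20% v/v), 30 °C, stopped at full conversion; MTBE extract dried and used directly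
Reagents that add atoms: none
Why: Hydride transfer from N5 of the reduced flavin mononucleotide to the β-carbon C8 of the enal, whose carbonyl is polarised by the histidine/asparagine pair of the active site, is followed by protonation of C7 by the conserved tyrosine on the other face (net anti addition of H2), while glucose dehydrogenase returns NADP+ to NADPH at the expense of glucose. The closest known reaction type is the ene-reductase reduction of 2-methyl-2-enals such as 2-methylpent-2-enal and α-methylcinnamaldehydes. No ring is closed. The new stereocentre C7 is controlled by the enzyme alone, through the orientation in which the pocket holds the enal at the moment of protonation, so the R sense rests on the enzyme chosen in the screen. The step needs chemoselectivity, and the substrate secures it, because only the alkene conjugated to the aldehyde is activated for hydride addition whereas the C11=C12 alkene and its allylic acetate carry no activating carbonyl. Enolisation of the α-methyl aldehyde should be held back by pH 7, a short contact time and the MTBE phase that takes up the product, and 4 goes into step 3 without chromatography.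

Step 3
Reactants: 4 (2E,7R)-3,7-dimethyl-8-oxooct-2-en-1-yl acetate; 5 4-methoxy-3-methylfuran-2(5H)-one
Product: 7 (2E,7R)-8-hydroxy-8-(3-methoxy-4-methyl-5-oxo-2,5-dihydrofuran-2-yl)-3,7-dimethyloct-2-en-1-yl acetate, via lithiated tetronate 6 (not isolated)
Conditions: 5 (1.3 equiv), LiN(i-Pr)2 (1.25 equiv), THF, −78 °C; then 4, −78 °C; AcOH quench at −78 °C
Reagents that add atoms: none
Why: Vinylogous aldol addition: LiN(i-Pr)2 removes the C5 hydrogen of the methyl tetronate to give a furanolate that adds to the aldehyde at −78 °C faster than it enolises C7 or attacks the acetate, and the two new centres (C5 and C6, formed as a mixture) are erased in step 4.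

Step 4
Reactants: 7 (2E,7R)-8-hydroxy-8-(3-methoxy-4-methyl-5-oxo-2,5-dihydrofuran-2-yl)-3,7-dimethyloct-2-en-1-yl acetate
Product: 9 (2E,7R)-8-[(2Z)-3-methoxy-4-methyl-5-oxofuran-2(5H)-ylidene]-3,7-dimethyloct-2-en-1-yl acetate, via C6 mesylate 8 (not isolated)
Conditions: MsCl, Et3N, CH2Cl2, 0 °C; then DBU, 0 °C to rt
Reagents that add atoms: none
Why: Mesylation followed by E1cB elimination through the acidic C5 hydrogen should give the conjugated ylidene tetronate mainly as the Z isomer, since the E isomer would press C7 against the C4 methoxy group, while C7 itself is not involved.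

Step 5
Reactants: 9 (2E,7R)-8-[(2Z)-3-methoxy-4-methyl-5-oxofuran-2(5H)-ylidene]-3,7-dimethyloct-2-en-1-yl acetate
Product: 10 (5Z)-5-[(2R,6E)-8-hydroxy-2,6-dimethyloct-6-en-1-ylidene]-4-methoxy-3-methylfuran-2(5H)-one
Conditions: Novozym 435 (immobilised Candida antarctica lipase B), n-BuOH (5 equiv), MTBE, 35 °C
Reagents that add atoms: none
Why: Lipase-catalysed alcoholysis of a primary allylic acetate (geranyl acetate type substrate) removes the acetyl group at neutral pH, so no alkoxide can open the enol lactone or abstract the C7 hydrogen.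

Step 6
Reactants: 10 (5Z)-5-[(2R,6E)-8-hydroxy-2,6-dimethyloct-6-en-1-ylidene]-4-methoxy-3-methylfuran-2(5H)-one
Product: 11 (2E,7R)-8-[(2Z)-3-methoxy-4-methyl-5-oxofuran-2(5H)-ylidene]-3,7-dimethyloct-2-enal
Conditions: MnO2 (activated, excess), CH2Cl2, rt
Reagents that add atoms: none
Why: MnO2 oxidation is selective for the allylic alcohol and should give the E enal without touching the ylidene tetronate or C7.

Step 7
Reactants: 12 (R)-4-benzyl-3-propionyloxazolidin-2-one; 13 allyl iodide
Product: 15 (R)-4-benzyl-3-[(S)-2-methylpent-4-enoyl]oxazolidin-2-one, via sodium Z-enolate 14 (not isolated)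
Conditions: NaN(SiMe3)2, THF, −78 °C; then 13, −78 to −45 °C
Reagents that add atoms: none
Why: Evans asymmetric alkylation: the chelated Z sodium enolate is attacked by allyl iodide on the face away from the benzyl group, which with the R auxiliary sets the 2S centre that becomes C15.

Step 8
Reactants: 15 (R)-4-benzyl-3-[(S)-2-methylpent-4-enoyl]oxazolidin-2-one
Product: 16 (S)-2-methylpent-4-en-1-ol
Conditions: LiBH4, H2O (1 equiv), Et2O, 0 °C; careful concentration (volatile product)
Reagents that add atoms: none
Why: Reductive cleavage of the N-acyl oxazolidinone by LiBH4 attacks the exocyclic carbonyl and releases the primary alcohol without epimerisation, the auxiliary being recovered.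

Step 9
Reactants: 16 (S)-2-methylpent-4-en-1-ol
Product: 17 5-{[(2S)-2-methylpent-4-en-1-yl]sulfanyl}-1-phenyl-1H-tetrazole
Conditions: 1-phenyl-1H-tetrazole-5-thiol, PPh3, DIAD, THF, 0 °C to rt
Reagents that add atoms: 1-phenyl-1H-tetrazole-5-thiol, Sc1nnnn1-c1ccccc1
Why: Mitsunobu thioetherification of a primary alcohol with the acidic tetrazole thiol proceeds by SN2 displacement at C14 and leaves the adjacent stereocentre untouched.

Step 10
Reactants: 17 5-{[(2S)-2-methylpent-4-en-1-yl]sulfanyl}-1-phenyl-1H-tetrazole
Product: 18 5-{[(2S)-2-methylpent-4-en-1-yl]sulfonyl}-1-phenyl-1H-tetrazole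
Conditions: (NH4)6Mo7O24·4H2O (cat.), 30% H2O2, EtOH, 0 °C to rt
Reagents that add atoms: hydrogen peroxide, OO
Why: Molybdate-catalysed peroxide oxidation takes the sulfide through the sulfoxide to the sulfone and is inert towards an isolated terminal alkene.

Step 11
Reactants: 18 5-{[(2S)-2-methylpent-4-en-1-yl]sulfonyl}-1-phenyl-1H-tetrazole; 19 3-bromofuran
Product: 21 5-{[(2S)-5-(furan-3-yl)-2-methylpentyl]sulfonyl}-1-phenyl-1H-tetrazole, via B-alkyl-9-BBN borane 20 (not isolated)
Conditions: 9-BBN, THF, 0 °C to rt; then 19 (1.5 equiv), PdCl2(dppf) (dppf = 1,1'-bis(diphenylphosphino)ferrocene), K3PO4 (3 M aq.), DMF, rt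
Reagents that add atoms: none
Why: Anti-Markovnikov hydroboration with 9-BBN followed by B-alkyl Suzuki–Miyaura coupling with the heteroaryl bromide forms the C18–furan bond under mild phosphate base at room temperature, conditions under which the tetrazolyl sulfone should persist.

Step 12
Reactants: 21 5-{[(2S)-5-(furan-3-yl)-2-methylpentyl]sulfonyl}-1-phenyl-1H-tetrazole; 11 (2E,7R)-8-[(2Z)-3-methoxy-4-methyl-5-oxofuran-2(5H)-ylidene]-3,7-dimethyloct-2-enal
Product: 23 (5Z)-5-[(2R,6E,8E,10S)-13-(furan-3-yl)-2,6,10-trimethyltrideca-6,8-dien-1-ylidene]-4-methoxy-3-methylfuran-2(5H)-one, via potassium sulfonyl carbanion 22 (not isolated)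
Conditions: 21 (1.2 equiv), KN(SiMe3)2 (1.15 equiv), DME, −60 °C; then 11 (1.0 equiv), −60 °C to rt
Reagents that add atoms: none
Why: Julia–Kocienski olefination: the premetalated phenyltetrazolyl sulfone adds to the enal, and Smiles rearrangement with loss of SO2 and the tetrazololate should give the 13E alkene (anti adduct favoured with potassium in DME), the slight excess of sulfone over base leaving no free amide to attack the tetronate or C7.

Step 13
Reactants: 23 (5Z)-5-[(2R,6E,8E,10S)-13-(furan-3-yl)-2,6,10-trimethyltrideca-6,8-dien-1-ylidene]-4-methoxy-3-methylfuran-2(5H)-one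
Product: 25 (5Z)-5-[(2R,6E,8E,10S)-13-(furan-3-yl)-2,6,10-trimethyltrideca-6,8-dien-1-ylidene]-4-hydroxy-3-methylfuran-2(5H)-one, via lithium tetronate 24 (not isolated)
Conditions: LiCl (excess), DMSO, 50 °C; then cold dilute aq. HCl to pH 3, extraction
Reagents that add atoms: none
Why: SN2 O-demethylation by chloride at the methyl group of the vinylogous carbonate (the tetronate is a good leaving group) proceeds under neutral conditions that spare furan, diene, ylidene geometry and both stereocentres, and mild acidification frees the tetronic acid.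

Compound list
1 | geranyl acetate | CC(C)=CCC/C(C)=C/COC(C)=O | starting material
2 | (2E,6E)-8-hydroxy-3,7-dimethylocta-2,6-dien-1-yl acetate | OC/C(C)=C/CC/C(C)=C/COC(C)=O | intermediate (not isolated)
3 | (2E,6E)-3,7-dimethyl-8-oxoocta-2,6-dien-1-yl acetate | O=C/C(C)=C/CC/C(C)=C/COC(C)=O | intermediate
4 | (2E,7R)-3,7-dimethyl-8-oxooct-2-en-1-yl acetate | O=C[C@H](C)CCC/C(C)=C/COC(C)=O | intermediate
5 | 4-methoxy-3-methylfuran-2(5H)-one | COC1=C(C)C(=O)OC1 | starting material
6 | lithium 4-methoxy-3-methylfuran-2-olate (5 lithiated at C5) | [Li+].[O-]c1occ(OC)c1C | intermediate (not isolated)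
7 | (2E,7R)-8-hydroxy-8-(3-methoxy-4-methyl-5-oxo-2,5-dihydrofuran-2-yl)-3,7-dimethyloct-2-en-1-yl acetate (mixture at the two carbinol-side centres) | CC1=C(OC)C(OC1=O)C(O)[C@H](C)CCC/C(C)=C/COC(C)=O | intermediate
8 | (2E,7R)-8-(3-methoxy-4-methyl-5-oxo-2,5-dihydrofuran-2-yl)-3,7-dimethyl-8-[(methylsulfonyl)oxy]oct-2-en-1-yl acetate | CC1=C(OC)C(OC1=O)C(OS(C)(=O)=O)[C@H](C)CCC/C(C)=C/COC(C)=O | intermediate (not isolated)
9 | (2E,7R)-8-[(2Z)-3-methoxy-4-methyl-5-oxofuran-2(5H)-ylidene]-3,7-dimethyloct-2-en-1-yl acetate | CC1=C(OC)/C(=C/[C@H](C)CCC/C(C)=C/COC(C)=O)OC1=O | intermediate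
10 | (5Z)-5-[(2R,6E)-8-hydroxy-2,6-dimethyloct-6-en-1-ylidene]-4-methoxy-3-methylfuran-2(5H)-one | CC1=C(OC)/C(=C/[C@H](C)CCC/C(C)=C/CO)OC1=O | intermediate
11 | (2E,7R)-8-[(2Z)-3-methoxy-4-methyl-5-oxofuran-2(5H)-ylidene]-3,7-dimethyloct-2-enal | CC1=C(OC)/C(=C/[C@H](C)CCC/C(C)=C/C=O)OC1=O | intermediate
12 | (R)-4-benzyl-3-propionyloxazolidin-2-one | CCC(=O)N1[C@H](Cc2ccccc2)COC1=O | starting material
13 | allyl iodide | C=CCI | starting material
14 | sodium Z-enolate of 12 | [Na+].C/C=C(\[O-])N1[C@H](Cc2ccccc2)COC1=O | intermediate (not isolated)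
15 | (R)-4-benzyl-3-[(S)-2-methylpent-4-enoyl]oxazolidin-2-one | C=CC[C@H](C)C(=O)N1[C@H](Cc2ccccc2)COC1=O | intermediate
16 | (S)-2-methylpent-4-en-1-ol | C=CC[C@H](C)CO | intermediate
17 | 5-{[(2S)-2-methylpent-4-en-1-yl]sulfanyl}-1-phenyl-1H-tetrazole | C=CC[C@H](C)CSc1nnnn1-c1ccccc1 | intermediate
18 | 5-{[(2S)-2-methylpent-4-en-1-yl]sulfonyl}-1-phenyl-1H-tetrazole | C=CC[C@H](C)CS(=O)(=O)c1nnnn1-c1ccccc1 | intermediate
19 | 3-bromofuran | Brc1ccoc1 | starting material
20 | 9-{(4S)-4-methyl-5-[(1-phenyl-1H-tetrazol-5-yl)sulfonyl]pentyl}-9-borabicyclo[3.3.1]nonane | C1CC2CCCC(C1)B2CCC[C@H](C)CS(=O)(=O)c1nnnn1-c1ccccc1 | intermediate (not isolated)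
21 | 5-{[(2S)-5-(furan-3-yl)-2-methylpentyl]sulfonyl}-1-phenyl-1H-tetrazole | C[C@@H](CCCc1ccoc1)CS(=O)(=O)c1nnnn1-c1ccccc1 | intermediate
22 | potassium salt of 21 metalated at the carbon next to sulfur | [K+].C[C@@H](CCCc1ccoc1)[CH-]S(=O)(=O)c1nnnn1-c1ccccc1 | intermediate (not isolated)
23 | (5Z)-5-[(2R,6E,8E,10S)-13-(furan-3-yl)-2,6,10-trimethyltrideca-6,8-dien-1-ylidene]-4-methoxy-3-methylfuran-2(5H)-one | CC1=C(OC)/C(=C/[C@H](C)CCC/C(C)=C/C=C/[C@@H](C)CCCc2ccoc2)OC1=O | intermediate
24 | lithium salt of the target tetronic acid | [Li+].CC1=C([O-])/C(=C/[C@H](C)CCC/C(C)=C/C=C/[C@@H](C)CCCc2ccoc2)OC1=O | intermediate (not isolated)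
25 | (5Z)-5-[(2R,6E,8E,10S)-13-(furan-3-yl)-2,6,10-trimethyltrideca-6,8-dien-1-ylidene]-4-hydroxy-3-methylfuran-2(5H)-one (CNP0223721.1) | CC1=C(O)/C(=C/[C@H](C)CCC/C(C)=C/C=C/[C@@H](C)CCCc2ccoc2)OC1=O | target

Total step count: 13. Longest linear sequence: 8 steps (steps 1–6, 12 and 13, from geranyl acetate); the sulfone branch (steps 7–11) joins at step 12.

Steps most likely to fail

Step 2. The enzyme may discriminate the two faces of C7 too weakly in the R sense, or the aldehyde may lose configuration by enolisation in the buffer. The fallback replaces the enzymatic conjugate reduction by a hydroxyl-directed hydrogenation. It sets out from compound 2, obtained by stopping step 1 before the MnO2 stage and returning any 3 in the crude to 2 with NaBH4/CeCl3. Hydrogenation with Ru(OAc)2(BINAP) and H2 in MeOH (Noyori hydrogenation of an allylic alcohol, which leaves the C11=C12 alkene of the allylic acetate alone) should give the configurationally stable alcohol (2E,7R)-8-hydroxy-3,7-dimethyloct-2-en-1-yl acetate F1. The BINAP antipode that leads to 7R is fixed by a trial with both antipodes and Mosher ester analysis. Dess–Martin periodinane buffered with NaHCO3 then oxidises F1 just before step 3, and the fallback comes back to the route at compound 4.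

Step 12. The sulfonyl carbanion or residual amide base may attack the ylidene tetronate (addition at the lactone, abstraction of the C7 hydrogen with loss of configuration), and the E preference at C13=C14 may be incomplete. The fallback moves the olefination to a substrate without the tetronate and sets out from compound 4. CH(OMe)3 with pyridinium p-toluenesulfonate in MeOH gives (2E,7R)-8,8-dimethoxy-3,7-dimethyloct-2-en-1-yl acetate F2. K2CO3 in MeOH gives (2E,7R)-8,8-dimethoxy-3,7-dimethyloct-2-en-1-ol F3, and MnO2 gives (2E,7R)-8,8-dimethoxy-3,7-dimethyloct-2-enal F4. Olefination of F4 with carbanion 22 (from 21) gives 3-[(4S,5E,7E,12R)-13,13-dimethoxy-4,8,12-trimethyltrideca-5,7-dien-1-yl]furan F5, from which a minor 13Z isomer can be removed on AgNO3-impregnated silica before the tetronate is present. Pyridinium p-toluenesulfonate in wet acetone frees (2R,6E,8E,10S)-13-(furan-3-yl)-2,6,10-trimethyltrideca-6,8-dienal F6. Addition of lithiated tetronate 6 at −78 °C gives 5-[(2R,6E,8E,10S)-13-(furan-3-yl)-1-hydroxy-2,6,10-trimethyltrideca-6,8-dien-1-yl]-4-methoxy-3-methylfuran-2(5H)-one F7. MsCl/Et3N forms the corresponding C6 methanesulfonate F8 in the flask, and DBU eliminates it, so that the fallback comes back to the route at compound 23.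

Step 11. Aqueous phosphate may degrade the tetrazolyl sulfone (ipso substitution at the tetrazole carbon, deprotonation next to sulfur), and the tetrazole may slow transmetalation by binding palladium. The fallback installs the furan before sulfur and sets out from compound 16. Two equivalents of 9-BBN carry the hydroxyl as its borinate and give, in the flask, 9-{(4S)-5-[(9-borabicyclo[3.3.1]nonan-9-yl)oxy]-4-methylpentyl}-9-borabicyclo[3.3.1]nonane F9. Coupling with 19 (PdCl2(dppf), aq. NaOH, THF) gives (2S)-5-(furan-3-yl)-2-methylpentan-1-ol F10. Mitsunobu reaction with 1-phenyl-1H-tetrazole-5-thiol gives 5-{[(2S)-5-(furan-3-yl)-2-methylpentyl]sulfanyl}-1-phenyl-1H-tetrazole F11. Oxidation with (NH4)6Mo7O24·4H2O/H2O2 in EtOH at 0 °C, which should oxidise sulfur much faster than a 3-alkylfuran, brings the fallback back to the route at compound 21.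

Further compounds
F1 | step 2 | (2E,7R)-8-hydroxy-3,7-dimethyloct-2-en-1-yl acetate | OC[C@H](C)CCC/C(C)=C/COC(C)=O
F2 | step 12 | (2E,7R)-8,8-dimethoxy-3,7-dimethyloct-2-en-1-yl acetate | COC(OC)[C@H](C)CCC/C(C)=C/COC(C)=O
F3 | step 12 | (2E,7R)-8,8-dimethoxy-3,7-dimethyloct-2-en-1-ol | COC(OC)[C@H](C)CCC/C(C)=C/CO
F4 | step 12 | (2E,7R)-8,8-dimethoxy-3,7-dimethyloct-2-enal | COC(OC)[C@H](C)CCC/C(C)=C/C=O
F5 | step 12 | 3-[(4S,5E,7E,12R)-13,13-dimethoxy-4,8,12-trimethyltrideca-5,7-dien-1-yl]furan | COC(OC)[C@H](C)CCC/C(C)=C/C=C/[C@@H](C)CCCc1ccoc1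
F6 | step 12 | (2R,6E,8E,10S)-13-(furan-3-yl)-2,6,10-trimethyltrideca-6,8-dienal | O=C[C@H](C)CCC/C(C)=C/C=C/[C@@H](C)CCCc1ccoc1
F7 | step 12 | 5-[(2R,6E,8E,10S)-13-(furan-3-yl)-1-hydroxy-2,6,10-trimethyltrideca-6,8-dien-1-yl]-4-methoxy-3-methylfuran-2(5H)-one | CC1=C(OC)C(OC1=O)C(O)[C@H](C)CCC/C(C)=C/C=C/[C@@H](C)CCCc1ccoc1
F8 | step 12 | C6 methanesulfonate of F7 | CC1=C(OC)C(OC1=O)C(OS(C)(=O)=O)[C@H](C)CCC/C(C)=C/C=C/[C@@H](C)CCCc1ccoc1
F9 | step 11 | 9-{(4S)-5-[(9-borabicyclo[3.3.1]nonan-9-yl)oxy]-4-methylpentyl}-9-borabicyclo[3.3.1]nonane | C1CC2CCCC(C1)B2CCC[C@H](C)COB1C2CCCC1CCC2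
F10 | step 11 | (2S)-5-(furan-3-yl)-2-methylpentan-1-ol | OC[C@@H](C)CCCc1ccoc1
F11 | step 11 | 5-{[(2S)-5-(furan-3-yl)-2-methylpentyl]sulfanyl}-1-phenyl-1H-tetrazole | C[C@@H](CCCc1ccoc1)CSc1nnnn1-c1ccccc1
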